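**Plan**

1. Retrosynthetic cuts, in order: the methyl ester and silyl ether (deprotection); both pyran-ring bonds that end on the benzene ring, C4–C4a and O1–C8a, in one operation; the C2'=C3' enoate alkene of the side chain; the two ends of a farnesol-derived chain.
2. Enabling feature: the pyran ring meets the benzene ring at the adjacent carbons C4a and C8a, while O1, the quaternary C2 and the cis C3=C4 alkene form a four-atom unit that can be carried intact as a (Z)-γ-hydroxyvinyl iodide. Annulating it onto an arene with boron at C4a and bromine at C8a closes the ring without ever breaking the C2–O1 bond.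
3. Forward order: (2E,6E)-farnesol → distal epoxide → asymmetric 2,3-epoxidation → epoxy chloride → iodoalkynol → (Z)-vinyl iodide → aldehyde → (Z)-enoate; the arene is made from 4-amino-3-methylphenol; the palladium-catalysed annulation closes the pyran ring last, followed by deprotection.
4. Stereochemistry: C2 (R) comes from Katsuki–Sharpless epoxidation with D-(−)-diethyl tartrate and is retained throughout; the 6'E alkene comes from farnesol; the 2'Z enoate from Still–Gennari olefination; the cis C3=C4 geometry from diimide reduction of the iodoalkyne.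

Key step: step 13

Remark: the distal oxirane carbon in 2–8 is formed without control and carried as both configurations; it becomes the sp2 aldehyde carbon in step 6 and does not reach the target.

**Route**

Step 1
Reactants: 1 (2E,6E)-farnesol
Product: 3 (2E,6E)-10,11-epoxy-3,7,11-trimethyldodeca-2,6-dien-1-ol (both configurations at C10), via bromohydrin 2 (not isolated)
Conditions: NBS (1.1 equiv), THF/H2O, 0 °C; then K2CO3, MeOH, rt
Reagents that add atoms: water, O (epoxide oxygen); N-bromosuccinimide, O=C1CCC(=O)N1Br (bromine of 2 only)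
Why: Terminal-selective bromohydrin formation followed by Williamson-type epoxide closure: in aqueous THF the distal trisubstituted alkene of the folded chain is the most accessible electron-rich site (the 2,3-alkene is deactivated by the allylic oxygen), water opens the bromonium ion at the tertiary carbon, and carbonate closes the epoxide; C10 is uncontrolled and is removed in step 6.

Step 2
Reactants: 3 (2E,6E)-10,11-epoxyfarnesol
Product: 4 (2R,3R,6E)-2,3:10,11-diepoxy-3,7,11-trimethyldodec-6-en-1-ol
Conditions: Ti(OiPr)4 (10 mol %), D-(−)-diethyl tartrate (12 mol %), t-BuOOH, 4 Å MS, CH2Cl2, −20 °C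
Reagents that add atoms: tert-butyl hydroperoxide, CC(C)(C)OO
Why: Katsuki–Sharpless asymmetric epoxidation acts only on the allylic alcohol, and with D-(−)-diethyl tartrate the titanium tartrate complex should deliver oxygen to the face of the (E)-alkene that gives the (2R,3R)-epoxide (the mirror image of the (2S,3S) outcome of L-(+)-tartrate with geraniol-type substrates), which fixes the later C2 of the chromene as R.

Step 3
Reactants: 4 (2R,3R)-diepoxy alcohol
Product: 5 (2S,3R,6E)-1-chloro-2,3:10,11-diepoxy-3,7,11-trimethyldodec-6-ene (same spatial arrangement as 4; the C2 descriptor changes because of chlorine)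
Conditions: PPh3, CCl4, NaHCO3, reflux
Reagents that add atoms: carbon tetrachloride, ClC(Cl)(Cl)Cl
Why: Appel reaction: the primary alcohol is converted to the chloride through an alkoxyphosphonium ion under neutral conditions that leave both epoxides and the stereocenters untouched.

Step 4
Reactants: 5 epoxy chloride
Product: 7 (3R,6E)-10,11-epoxy-1-iodo-3,7,11-trimethyldodec-6-en-1-yn-3-ol, via dilithium alkynolate 6 (not isolated)
Conditions: n-BuLi (3.2 equiv), THF, −78 to −30 °C; then I2 (1.1 equiv), −78 to 0 °C
Reagents that add atoms: iodine, [I][I]; n-butyllithium, [Li]CCCC (lithium of 6 only)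
Why: Base-induced eliminative opening of a 2,3-epoxy chloride (deprotonation at the chloromethyl carbon, β-elimination with epoxide opening, dehydrochlorination and acetylide formation) gives the tertiary propargylic alkoxide with retention because the C3–O bond is never broken, and the lithium acetylide is then iodinated; the hindered distal epoxide should survive n-BuLi at low temperature.

Step 5
Reactants: 7 iodoalkynol
Product: 8 (1Z,3R,6E)-10,11-epoxy-1-iodo-3,7,11-trimethyldodeca-1,6-dien-3-ol
Conditions: 2-nitrobenzenesulfonylhydrazide, Et3N, THF/i-PrOH, rt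
Reagents that add atoms: none
Why: Diimide generated in situ transfers two hydrogens to the same face of the iodoalkyne (concerted syn reduction), which gives the (Z)-vinyl iodide needed for ring closure, while trisubstituted alkenes, the epoxide and the C–I bond are inert to diimide.

Step 6
Reactants: 8 (Z)-vinyl iodide epoxide
Product: 9 (4E,8R,9Z)-8-hydroxy-10-iodo-4,8-dimethyldeca-4,9-dienal
Conditions: H5IO6 (1.2 equiv), THF/Et2O, 0 °C, short reaction time
Reagents that add atoms: none
Why: Periodic acid hydrolyses the trisubstituted epoxide (water entering at the tertiary carbon, so that the aldehyde oxygen is the former epoxide oxygen) and cleaves the glycol in the same pot (oxidative glycol cleavage), which excises the uncontrolled center as acetone; at 0 °C the tertiary allylic alcohol should not ionise.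

Step 7
Reactants: 10 methyl 2-[bis(2,2,2-trifluoroethoxy)phosphoryl]acetate; 11 5-bromo-2-methylpent-2-ene
Product: 12 methyl 2-[bis(2,2,2-trifluoroethoxy)phosphoryl]-6-methylhept-5-enoate (racemic)
Conditions: NaH, DMF, NaI (cat.), 0 to 50 °C
Reagents that add atoms: none
Why: SN2 C-alkylation of the sodium salt of the phosphonoacetate with the primary homoallylic bromide (iodide catalysis); the new α-center is racemic and is destroyed in step 8.

Step 8
Reactants: 9 aldehyde; 12 α-alkylated phosphonate
Product: 13 methyl (2Z,6E,10R,11Z)-10-hydroxy-12-iodo-6,10-dimethyl-2-(4-methylpent-3-en-1-yl)dodeca-2,6,11-trienoate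
Conditions: KN(SiMe3)2, 18-crown-6, THF, −78 °C
Reagents that add atoms: none
Why: Still–Gennari modification of the Horner–Wadsworth–Emmons reaction: with the electron-poor bis(trifluoroethyl) phosphonate and a dissociated potassium counter-ion the first-formed adduct eliminates faster than it equilibrates, which places the ester cis to the aldehyde-derived chain (2Z), and at −78 °C the free tertiary alcohol and the vinyl iodide are not touched.

Step 9
Reactants: 14 4-amino-3-methylphenol
Product: 15 2-methyl-4-[(triisopropylsilyl)oxy]aniline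
Conditions: i-Pr3SiCl, imidazole, DMF, rt
Reagents that add atoms: chlorotriisopropylsilane, CC(C)[Si](Cl)(C(C)C)C(C)C
Why: Chemoselective O-silylation: the phenol is silylated, whereas any N-silylated aniline is hydrolysed on work-up.

Step 10
Reactants: 15 silyloxy aniline
Product: 16 2-iodo-6-methyl-4-[(triisopropylsilyl)oxy]aniline
Conditions: I2, NaHCO3, CH2Cl2/H2O, rt
Reagents that add atoms: iodine, [I][I]
Why: Electrophilic aromatic iodination directed by the amino group to its only free ortho position, the other ortho position and the para position being occupied.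

Step 11
Reactants: 16 iodoaniline
Product: 17 (4-bromo-3-iodo-5-methylphenoxy)triisopropylsilane
Conditions: t-BuONO, CuBr2, MeCN, 0 °C to rt
Reagents that add atoms: CuBr2, Br[Cu]Br
Why: Non-aqueous Sandmeyer bromination: diazotisation by the alkyl nitrite, loss of nitrogen to the aryl radical and bromine-atom transfer from CuBr2, under neutral conditions that spare the silyl ether and the aryl iodide.

Step 12
Reactants: 17 bromo-iodoarene
Product: 19 [4-bromo-3-methyl-5-(4,4,5,5-tetramethyl-1,3,2-dioxaborolan-2-yl)phenoxy]triisopropylsilane, via aryl Grignard reagent 18 (not isolated)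
Conditions: i-PrMgCl·LiCl, THF, −40 °C; then i-PrOBpin, −40 °C to rt
Reagents that add atoms: 2-isopropoxy-4,4,5,5-tetramethyl-1,3,2-dioxaborolane, CC(C)OB1OC(C)(C)C(C)(C)O1; isopropylmagnesium chloride, CC(C)[Mg]Cl (magnesium and chlorine of 18 only)
Why: Iodine–magnesium exchange is much faster at the C–I than at the C–Br bond and the ortho-bromoaryl Grignard reagent does not eliminate to an aryne at −40 °C, so that borylation places boron at the later C4a.

Step 13
Reactants: 13 (Z)-γ-hydroxyvinyl iodide with the complete side chain; 19 ortho-bromoarylboronate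
Product: 21 methyl (2Z,6E)-9-[(2R)-2,8-dimethyl-6-(triisopropylsilyloxy)-2H-chromen-2-yl]-6-methyl-2-(4-methylpent-3-en-1-yl)nona-2,6-dienoate, via bromoaryl alkenyl carbinol 20 (not isolated)
Conditions: Pd(OAc)2 (5 mol %), 2-(di-tert-butylphosphino)-1,1'-binaphthyl (10 mol %), K3PO4·H2O, toluene, 40 °C; then 90 °C
Reagents that add atoms: none
Why: Zerovalent palladium inserts first into the vinyl C–I bond of 13, and transmetalation with the phosphate-activated boronate followed by reductive elimination gives the (Z)-styrenyl carbinol 20 with retention of alkene geometry (Suzuki–Miyaura coupling, forming C4–C4a). On warming, the same catalyst inserts into the aryl C–Br bond, the tertiary alkoxide replaces bromide on palladium, and C–O reductive elimination forms O1–C8a; the closest known reaction type is the Buchwald–Hartwig-type intramolecular etherification of aryl bromides with tertiary alcohols. The pyran ring is thus closed by intramolecular aryl–oxygen reductive elimination onto C8a, a six-membered ring from a seven-membered aryl(alkoxo)palladium chelate; the cis C3=C4 geometry holds the alkoxide within reach, and the tertiary alkoxide has no β-hydrogen, so β-hydride elimination is excluded. No stereocenter is created: C2 keeps the R configuration set in step 2 because the C2–O1 bond is never broken. The step needs chemoselectivity (vinyl iodide before the doubly ortho-substituted aryl bromide, secured by the reactivity gap and the two temperature stages), regiochemistry (fixed by boron at C4a and bromine at C8a) and C–O reductive elimination faster than β-carbon elimination or hydrodebromination (favoured by the bulky, electron-rich di-tert-butylbiaryl phosphine).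

Step 14
Reactants: 21 silyl-protected chromene methyl ester
Product: 23 (R)-sargachromenol, via phenol methyl ester 22 (not isolated)
Conditions: Bu4NF, THF, 0 °C; then LiOH·H2O, MeOH/H2O, 45 °C, argon; cold dilute HCl to pH 3–4
Reagents that add atoms: lithium hydroxide, [Li+].[OH-] (oxygen of the carboxyl OH)
Why: Fluoride-induced cleavage of the aryl silyl ether followed by saponification of the methyl ester (acyl–oxygen cleavage); neither operation touches C2, the chromene or the alkene geometries, and exclusion of air protects the electron-rich phenoxide.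

**Compound list**

1 | (2E,6E)-farnesol, (2E,6E)-3,7,11-trimethyldodeca-2,6,10-trien-1-ol | CC(C)=CCC/C(C)=C/CC/C(C)=C/CO | starting material
2 | (2E,6E)-10-bromo-3,7,11-trimethyldodeca-2,6-diene-1,11-diol (both configurations at C10) | CC(C)(O)C(Br)CC/C(C)=C/CC/C(C)=C/CO | intermediate
3 | (2E,6E)-10,11-epoxy-3,7,11-trimethyldodeca-2,6-dien-1-ol (both configurations at C10) | CC1(C)OC1CC/C(C)=C/CC/C(C)=C/CO | intermediate
4 | (2R,3R,6E)-2,3:10,11-diepoxy-3,7,11-trimethyldodec-6-en-1-ol (both configurations at C10) | CC1(C)OC1CC/C(C)=C/CC[C@@]2(C)O[C@@H]2CO | intermediate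
5 | (2S,3R,6E)-1-chloro-2,3:10,11-diepoxy-3,7,11-trimethyldodec-6-ene (both configurations at C10) | CC1(C)OC1CC/C(C)=C/CC[C@@]2(C)O[C@@H]2CCl | intermediate
6 | dilithium salt (acetylide and alkoxide) of (3R,6E)-10,11-epoxy-3,7,11-trimethyldodec-6-en-1-yn-3-ol | CC1(C)OC1CC/C(C)=C/CC[C@@](C)(O[Li])C#C[Li] | intermediate
7 | (3R,6E)-10,11-epoxy-1-iodo-3,7,11-trimethyldodec-6-en-1-yn-3-ol | CC1(C)OC1CC/C(C)=C/CC[C@@](C)(O)C#CI | intermediate
8 | (1Z,3R,6E)-10,11-epoxy-1-iodo-3,7,11-trimethyldodeca-1,6-dien-3-ol | CC1(C)OC1CC/C(C)=C/CC[C@@](C)(O)/C=C\I | intermediate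
9 | (4E,8R,9Z)-8-hydroxy-10-iodo-4,8-dimethyldeca-4,9-dienal | O=CCC/C(C)=C/CC[C@@](C)(O)/C=C\I | intermediate
10 | methyl 2-[bis(2,2,2-trifluoroethoxy)phosphoryl]acetate | COC(=O)CP(=O)(OCC(F)(F)F)OCC(F)(F)F | starting material
11 | 5-bromo-2-methylpent-2-ene | CC(C)=CCCBr | starting material
12 | methyl 2-[bis(2,2,2-trifluoroethoxy)phosphoryl]-6-methylhept-5-enoate (racemic) | CC(C)=CCCC(C(=O)OC)P(=O)(OCC(F)(F)F)OCC(F)(F)F | intermediate
13 | methyl (2Z,6E,10R,11Z)-10-hydroxy-12-iodo-6,10-dimethyl-2-(4-methylpent-3-en-1-yl)dodeca-2,6,11-trienoate | CC(C)=CCC/C(=C/CC/C(C)=C/CC[C@@](C)(O)/C=C\I)C(=O)OC | intermediate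
14 | 4-amino-3-methylphenol | Cc1cc(O)ccc1N | starting material
15 | 2-methyl-4-[(triisopropylsilyl)oxy]aniline | Cc1cc(O[Si](C(C)C)(C(C)C)C(C)C)ccc1N | intermediate
16 | 2-iodo-6-methyl-4-[(triisopropylsilyl)oxy]aniline | Cc1cc(O[Si](C(C)C)(C(C)C)C(C)C)cc(I)c1N | intermediate
17 | (4-bromo-3-iodo-5-methylphenoxy)triisopropylsilane | Cc1cc(O[Si](C(C)C)(C(C)C)C(C)C)cc(I)c1Br | intermediate
18 | [2-bromo-3-methyl-5-(triisopropylsilyloxy)phenyl]magnesium chloride | Cc1cc(O[Si](C(C)C)(C(C)C)C(C)C)cc([Mg]Cl)c1Br | intermediate
19 | [4-bromo-3-methyl-5-(4,4,5,5-tetramethyl-1,3,2-dioxaborolan-2-yl)phenoxy]triisopropylsilane | Cc1cc(O[Si](C(C)C)(C(C)C)C(C)C)cc(B2OC(C)(C)C(C)(C)O2)c1Br | intermediate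
20 | methyl (2Z,6E,10R,11Z)-12-[2-bromo-3-methyl-5-(triisopropylsilyloxy)phenyl]-10-hydroxy-6,10-dimethyl-2-(4-methylpent-3-en-1-yl)dodeca-2,6,11-trienoate | CC(C)=CCC/C(=C/CC/C(C)=C/CC[C@@](C)(O)/C=C\c1cc(O[Si](C(C)C)(C(C)C)C(C)C)cc(C)c1Br)C(=O)OC | intermediate
21 | methyl (2Z,6E)-9-[(2R)-2,8-dimethyl-6-(triisopropylsilyloxy)-2H-chromen-2-yl]-6-methyl-2-(4-methylpent-3-en-1-yl)nona-2,6-dienoate | CC(C)=CCC/C(=C/CC/C(C)=C/CC[C@]1(C)C=Cc2cc(O[Si](C(C)C)(C(C)C)C(C)C)cc(C)c2O1)C(=O)OC | intermediate
22 | methyl (2Z,6E)-9-[(2R)-6-hydroxy-2,8-dimethyl-2H-chromen-2-yl]-6-methyl-2-(4-methylpent-3-en-1-yl)nona-2,6-dienoate | CC(C)=CCC/C(=C/CC/C(C)=C/CC[C@]1(C)C=Cc2cc(O)cc(C)c2O1)C(=O)OC | intermediate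
23 | (R)-sargachromenol, (2Z,6E)-9-[(2R)-6-hydroxy-2,8-dimethyl-2H-chromen-2-yl]-6-methyl-2-(4-methylpent-3-en-1-yl)nona-2,6-dienoic acid | CC(C)=CCC/C(=C/CC/C(C)=C/CC[C@]1(C)C=Cc2cc(O)cc(C)c2O1)C(=O)O | target

**Step count**

Total: 14 steps (two-stage one-pot operations counted once). Longest linear sequence: 9 steps from farnesol (steps 1–6, 8, 13, 14).

**Steps most likely to fail, with fallbacks**

Step 13. The aryl–oxygen reductive elimination at the doubly ortho-substituted arylpalladium alkoxide may be slow, so that β-carbon elimination of the tertiary alkoxide, hydrodebromination or capture by hydroxide takes over; loss of the Z geometry at the vinylpalladium stage is a lesser concern. Fallback: the two bond formations are uncoupled and the ether bond is made by a different metal and mechanism. Setting out from 13 and 19, only the Suzuki–Miyaura stage is run (Pd(PPh3)4, aqueous K3PO4, THF, 40 °C) and the bromoaryl alkenyl carbinol 20 is isolated. The ring is then closed by a copper-mediated Ullmann-type etherification (CuI, 3,4,7,8-tetramethyl-1,10-phenanthroline, Cs2CO3, toluene, 110 °C), which avoids the palladium alkoxide altogether and comes back to the route at 21. This fallback makes no compound outside the list (F0).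

Step 7. Alkylation of the weakly nucleophilic, base-sensitive bis(trifluoroethyl) phosphonoacetate anion with an unactivated homoallylic bromide may stall, over-alkylate, lose trifluoroethoxide by exchange at phosphorus, or be outrun by elimination of the bromide to the diene. Fallback: the carbon–carbon bond is made on a robust phosphonate and the phosphorus esters are exchanged afterwards. Setting out from 11, commercial trimethyl phosphonoacetate is alkylated (NaH, DMSO, NaI cat.) to methyl 2-(dimethoxyphosphoryl)-6-methylhept-5-enoate F1. Me3SiBr with pyridine in CH2Cl2 converts it into methyl 2-[bis(trimethylsilyloxy)phosphoryl]-6-methylhept-5-enoate F2. Oxalyl chloride with catalytic DMF gives methyl 2-(dichlorophosphoryl)-6-methylhept-5-enoate F3, and 2,2,2-trifluoroethanol with Et3N then gives 12, where the route is rejoined.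

Step 4. n-BuLi may attack or isomerise the distal epoxide, or the double elimination may stop at the chlorovinyl stage. Fallback: the order of events is changed so that no epoxide other than the reacting one meets the strong base. Setting out from 1, Katsuki–Sharpless epoxidation (Ti(OiPr)4, D-(−)-diethyl tartrate, t-BuOOH) gives (2R,3R,6E)-2,3-epoxy-3,7,11-trimethyldodeca-6,10-dien-1-ol F4, and the Appel reaction gives (2S,3R,6E)-1-chloro-2,3-epoxy-3,7,11-trimethyldodeca-6,10-diene F5. n-BuLi leads through the dilithium salt of (3R,6E)-3,7,11-trimethyldodeca-6,10-dien-1-yn-3-ol F6, which is iodinated to (3R,6E)-1-iodo-3,7,11-trimethyldodeca-6,10-dien-1-yn-3-ol F7. Diimide reduction gives (1Z,3R,6E)-1-iodo-3,7,11-trimethyldodeca-1,6,10-trien-3-ol F8. Only then is the distal alkene converted with NBS in aqueous THF into (1Z,3R,6E)-10-bromo-1-iodo-3,7,11-trimethyldodeca-1,6-diene-3,11-diol F9, which K2CO3 in MeOH closes to 8, where the route is rejoined.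

**Further compounds**

F0 | step 13 | none | none
F1 | step 7 | methyl 2-(dimethoxyphosphoryl)-6-methylhept-5-enoate (racemic) | CC(C)=CCCC(C(=O)OC)P(=O)(OC)OC
F2 | step 7 | methyl 2-[bis(trimethylsilyloxy)phosphoryl]-6-methylhept-5-enoate (racemic) | CC(C)=CCCC(C(=O)OC)P(=O)(O[Si](C)(C)C)O[Si](C)(C)C
F3 | step 7 | methyl 2-(dichlorophosphoryl)-6-methylhept-5-enoate (racemic) | CC(C)=CCCC(C(=O)OC)P(=O)(Cl)Cl
F4 | step 4 | (2R,3R,6E)-2,3-epoxy-3,7,11-trimethyldodeca-6,10-dien-1-ol | CC(C)=CCC/C(C)=C/CC[C@@]1(C)O[C@@H]1CO
F5 | step 4 | (2S,3R,6E)-1-chloro-2,3-epoxy-3,7,11-trimethyldodeca-6,10-diene | CC(C)=CCC/C(C)=C/CC[C@@]1(C)O[C@@H]1CCl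
F6 | step 4 | dilithium salt (acetylide and alkoxide) of (3R,6E)-3,7,11-trimethyldodeca-6,10-dien-1-yn-3-ol | CC(C)=CCC/C(C)=C/CC[C@@](C)(O[Li])C#C[Li]
F7 | step 4 | (3R,6E)-1-iodo-3,7,11-trimethyldodeca-6,10-dien-1-yn-3-ol | CC(C)=CCC/C(C)=C/CC[C@@](C)(O)C#CI
F8 | step 4 | (1Z,3R,6E)-1-iodo-3,7,11-trimethyldodeca-1,6,10-trien-3-ol | CC(C)=CCC/C(C)=C/CC[C@@](C)(O)/C=C\I
F9 | step 4 | (1Z,3R,6E)-10-bromo-1-iodo-3,7,11-trimethyldodeca-1,6-diene-3,11-diol (both configurations at C10) | CC(C)(O)C(Br)CC/C(C)=C/CC[C@@](C)(O)/C=C\I
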